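**Retrosynthetic overview**
- Rings: A is the benzo ring of the chromanone, C its pyranone ring, B the 2-aryl ring, D the dimethylpyran ring fused to B.
- Last disconnection is C2–C1′, cut into two native electrophiles: C2 of a chromone and C6 of an aryl bromide. C2 is made nucleophilic as a 1-silyloxyallylnickel species (a homoenolate equivalent of the chromanone) in an enantioselective reductive coupling that sets the only stereocentre.
- The chromone comes from 2,4-dihydroxy-3-prenylacetophenone plus a one-carbon aminal ester; the acetophenone comes from 2,4-dihydroxyacetophenone and prenyl bromide.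
- The aryl bromide (6-bromo-2,2-dimethyl-2H-chromene) comes from 4-bromophenol and 3-methylbut-2-enal.
- Ring order: ring A bought, ring C closed in step 2; ring B bought, ring D closed in step 3; the two halves joined in step 4.

Assumption: the sense of induction of the chiral ligand in step 4 cannot be predicted; the (S,S)-ligand is written, and its (R,R)-antipode is used if the first run gives the 2R product.

Step 1
Reactants: 1 2,4-dihydroxyacetophenone; 2 prenyl bromide (1-bromo-3-methylbut-2-ene)
Product: 3 1-[2,4-dihydroxy-3-(3-methylbut-2-en-1-yl)phenyl]ethanone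
Conditions: 2 (1.1 equiv), 10% aq KOH (2.2 equiv), 0 °C to rt
Reagents that add atoms: prenyl bromide (2), CC(C)=CCBr
Why: In water the potassium phenoxide of 1 is alkylated on carbon, preferentially at C3 between the two oxygen-bearing carbons (C-prenylation of an ambident phenolate, SN2 type), and 3 is separated by chromatography from the minor 5-prenyl and O-prenyl isomers (about 30% expected); no stereocentre is formed.

Step 2
Reactants: 3 1-[2,4-dihydroxy-3-(3-methylbut-2-en-1-yl)phenyl]ethanone; 4 tert-butoxybis(dimethylamino)methane
Product: 6 7-hydroxy-8-(3-methylbut-2-en-1-yl)-4H-chromen-4-one, via enaminone 5 (not isolated)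
Conditions: 4 (2.5 equiv), toluene, 80 °C; then AcOH, 60 °C
Reagents that add atoms: tert-butoxybis(dimethylamino)methane (4), CN(C)C(OC(C)(C)C)N(C)C
Why: The aminal ester aminomethylenates the methyl ketone to enaminone 5, and in warm acetic acid the ortho-OH adds to the enaminone carbon and dimethylamine leaves (enaminone route to chromones, addition–elimination), closing ring C; the tert-butoxy reagent cannot O-methylate the acidic 4-OH, and no stereocentre is formed.

Step 3
Reactants: 7 4-bromophenol; 8 3-methylbut-2-enal
Product: 11 6-bromo-2,2-dimethyl-2H-chromene, via benzodioxaborinine 9 (not isolated), via ortho-quinone methide 10 (not isolated)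
Conditions: 8 (1.5 equiv), PhB(OH)2 (1.0 equiv), EtCO2H (cat.), toluene, reflux, Dean–Stark
Reagents that add atoms: 3-methylbut-2-enal (8), CC(C)=CC=O
Why: Phenylboronic acid tethers phenol and enal so that hydroxyalkylation occurs only ortho to oxygen (9), which fragments on heating to ortho-quinone methide 10 and closes ring D by oxa-6π electrocyclisation (boronic acid-templated chromene annulation), with water as the only other product and no stereocentre.

Step 4
Reactants: 6 7-hydroxy-8-(3-methylbut-2-en-1-yl)-4H-chromen-4-one; 11 6-bromo-2,2-dimethyl-2H-chromene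
Product: 14 (2S)-2-(2,2-dimethyl-2H-chromen-6-yl)-7-hydroxy-8-(3-methylbut-2-en-1-yl)-2,3-dihydro-4H-chromen-4-one, via silyl ether 12 (not isolated), via bis-silyl enol ether 13 (not isolated)
Conditions: 11 (1.5 equiv), Et3SiCl (3 equiv), 2,6-lutidine (1.1 equiv), NiCl2(MeOCH2CH2OMe) (10 mol %), (S,S)-iPr-BiOX [(4S,4'S)-4,4'-di(propan-2-yl)-4,4',5,5'-tetrahydro-2,2'-bi-1,3-oxazole] (12 mol %), Mn powder (3 equiv), N,N-dimethylacetamide, 0 °C to rt; then 1 M aq HCl, THF, 0 °C
Reagents that add atoms: none
Why: Proposed new method: after in-flask silylation of the 7-OH (12), Et3SiCl-assisted oxidative addition of the chiral zerovalent nickel–bis(oxazoline) complex to the chromone gives a 1-silyloxyallylnickel species, i.e. a C2-nickelated silyl enol ether (homoenolate equivalent), so that C2, normally the electrophilic β-carbon, becomes the nucleophilic partner for the electrophilic aryl bromide 11 with Mn supplying the electrons; C2–aryl reductive elimination inside the chiral ligand sphere delivers the aryl group to one face and sets C2 as S in enol ether 13, which dilute acid hydrolyses to 14 without touching C2; the closest known reaction type is the racemic nickel-catalysed reductive conjugate addition of aryl halides to enones with a chlorosilane and Mn through 1-silyloxyallylnickel intermediates, combined with enantioselective nickel-catalysed reductive cross-electrophile coupling using chiral bis(oxazoline) ligands.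

**Compound list**
1 | 2,4-dihydroxyacetophenone | CC(=O)c1ccc(O)cc1O | starting material
2 | prenyl bromide (1-bromo-3-methylbut-2-ene) | CC(C)=CCBr | starting material
3 | 1-[2,4-dihydroxy-3-(3-methylbut-2-en-1-yl)phenyl]ethanone | CC(=O)c1ccc(O)c(CC=C(C)C)c1O | intermediate
4 | tert-butoxybis(dimethylamino)methane | CN(C)C(OC(C)(C)C)N(C)C | starting material
5 | (E)-1-[2,4-dihydroxy-3-(3-methylbut-2-en-1-yl)phenyl]-3-(dimethylamino)prop-2-en-1-one (not isolated) | CN(C)/C=C/C(=O)c1ccc(O)c(CC=C(C)C)c1O | intermediate
6 | 7-hydroxy-8-(3-methylbut-2-en-1-yl)-4H-chromen-4-one | CC(C)=CCc1c(O)ccc2c(=O)ccoc12 | intermediate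
7 | 4-bromophenol | Oc1ccc(Br)cc1 | starting material
8 | 3-methylbut-2-enal | CC(C)=CC=O | starting material
9 | 6-bromo-4-(2-methylprop-1-en-1-yl)-2-phenyl-4H-1,3,2-benzodioxaborinine (racemic, not isolated) | CC(C)=CC1OB(c2ccccc2)Oc2ccc(Br)cc12 | intermediate
10 | 4-bromo-6-(3-methylbut-2-en-1-ylidene)cyclohexa-2,4-dien-1-one (not isolated) | CC(C)=CC=C1C=C(Br)C=CC1=O | intermediate
11 | 6-bromo-2,2-dimethyl-2H-chromene | CC1(C)C=Cc2cc(Br)ccc2O1 | intermediate
12 | 8-(3-methylbut-2-en-1-yl)-7-(triethylsilyloxy)-4H-chromen-4-one (not isolated) | CC[Si](CC)(CC)Oc1ccc2c(=O)ccoc2c1CC=C(C)C | intermediate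
13 | (2S)-2-(2,2-dimethyl-2H-chromen-6-yl)-8-(3-methylbut-2-en-1-yl)-4,7-bis(triethylsilyloxy)-2H-chromene (not isolated) | CC(C)=CCc1c(O[Si](CC)(CC)CC)ccc2c1O[C@H](c1ccc3c(c1)C=CC(C)(C)O3)C=C2O[Si](CC)(CC)CC | intermediate
14 | (2S)-2-(2,2-dimethyl-2H-chromen-6-yl)-7-hydroxy-8-(3-methylbut-2-en-1-yl)-2,3-dihydro-4H-chromen-4-one | CC(C)=CCc1c(O)ccc2c1O[C@H](c1ccc3c(c1)C=CC(C)(C)O3)CC2=O | target

**Step count and risks**
Total steps: 4. Longest linear sequence: 3 (steps 1, 2 and 4).

Steps most likely to fail:

- **Step 4.** Neither the reactivity of a chromone in the silyloxyallylnickel coupling nor the enantioselectivity has precedent. Side paths are proto-demetalation to the 2-unsubstituted chromanone, homocoupling of 11, and opening of the allylic aryl ether of a 2H-chromene by zerovalent nickel. The fallback reverses the roles of the two partners. It sets out from 11: borylation with B2(OH)4 (Pd(OAc)2, XPhos, KOAc, EtOH, 80 °C) gives (2,2-dimethyl-2H-chromen-6-yl)boronic acid F1. F1 is then added to chromone 6 by enantioselective conjugate addition under divalent palladium catalysis (Pd(OCOCF3)2, t-BuPyOx in the antipode that gives 2S, NH4PF6, H2O, ClCH2CH2Cl, 60 °C). The route is rejoined at 14.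

- **Step 1.** C-prenylation of the phenolate is only moderately selective for C3 over C5 and oxygen, so the yield is low. The fallback fixes the position with a halogen. It sets out from 1: iodination between the two hydroxyl groups (I2, HIO3, aq EtOH) gives 1-(2,4-dihydroxy-3-iodophenyl)ethanone F2. Stille coupling of F2 with tributyl(3-methylbut-2-en-1-yl)stannane (Pd(PPh3)4, DMF, 90 °C) rejoins the route at 3.

- **Step 3.** The one-flask annulation may be sluggish on a phenol that carries no activating group. The fallback builds ring D by a sigmatropic route. It sets out from 7: O-alkylation with 3-chloro-3-methylbut-1-yne (K2CO3, KI, CuI cat., acetone, reflux) gives 1-bromo-4-[(2-methylbut-3-yn-2-yl)oxy]benzene F3. Heating F3 in N,N-diethylaniline at 190 °C (aryl propargyl ether Claisen rearrangement, 1,5-hydrogen shift, electrocyclisation) rejoins the route at 11.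

**Further compounds**
F1 | step 4 | (2,2-dimethyl-2H-chromen-6-yl)boronic acid | CC1(C)C=Cc2cc(B(O)O)ccc2O1
F2 | step 1 | 1-(2,4-dihydroxy-3-iodophenyl)ethanone | CC(=O)c1ccc(O)c(I)c1O
F3 | step 3 | 1-bromo-4-[(2-methylbut-3-yn-2-yl)oxy]benzene | C#CC(C)(C)Oc1ccc(Br)cc1
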